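**Strategy.** Rings D (cyclopentanone) and E (its fused γ‑lactone) hide a methylmalonyl unit: the ketone carbon, the neighbouring C–OH carbon and the lactone O–CH(CH3) carbon are the α‑ketol‑rearranged, reduced form of a 2‑methyl‑1,3‑dione bridging the two quaternary α‑carbons of ring C. The key step is therefore a double C‑acylation: a tricyclic β‑keto ester (rings A–C, the exocyclic‑methylene carbon still a ketone) and methylmalonyl dichloride give a bicyclo[3.3.1]nonane trione, forming both bridgehead bonds at once. Methylenation, hydroxylation, α‑ketol ring contraction and reduction–lactonisation complete the bicyclo[3.2.1]octane. The tricycle comes from an enol‑lactone‑initiated polyene cyclisation of an auxiliary‑derived anti‑aldol adduct.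

Key step: step 11

Remark on the chemistry: the carbon α to the ring C ketone that bears the methyl group (C‑4 of 3–6, the same carbon in 11–16) is formed racemic and epimerises freely, so it is drawn without a descriptor until it is fixed in step 11. Compound 17 is drawn as its all‑equatorial keto tautomer and 21/22 as one dione enol. The auxiliary and catalyst enantiomers were assigned by CIP analysis of the target string (lactone CH–O carbon R; aldol centres 12R,13S).

Step 1
Reactants: 1 geranyl bromide [(2E)-1-bromo-3,7-dimethylocta-2,6-diene]; 2 methyl 3-oxopentanoate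
Product: 3 methyl (6E)-4,7,11-trimethyl-3-oxododeca-6,10-dienoate (racemic at C-4)
Conditions: LiN(iPr)2 (2.1 equiv), THF, 0 °C; then 1, 0 °C → rt
Reagents that add atoms: none
Why: Alkylation of the β‑keto ester dianion occurs at the more basic terminal (C‑4) carbanion by SN2 displacement of the allylic bromide with retention of the (E)‑alkene; the new centre is racemic and labile.

Step 2
Reactants: 3 methyl (6E)-4,7,11-trimethyl-3-oxododeca-6,10-dienoate
Product: 4 methyl (2E,6E)-3-methoxy-4,7,11-trimethyldodeca-2,6,10-trienoate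
Conditions: HC(OMe)3, MeOH, p‑TsOH (cat.), rt
Reagents that add atoms: trimethyl orthoformate COC(OC)OC
Why: Acid‑catalysed enol etherification (ketalisation, then loss of methanol) should give the thermodynamic (E)‑β‑methoxy enoate, which masks the acidic β‑keto ester through steps 3–8 and later serves as a carbon‑only cyclisation terminator.

Step 3
Reactants: 4 methyl (2E,6E)-3-methoxy-4,7,11-trimethyldodeca-2,6,10-trienoate
Product: 6 methyl (2E,6E,10E)-3-methoxy-4,7,11-trimethyl-12-oxododeca-2,6,10-trienoate, via allylic alcohol 5 (not isolated)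
Conditions: SeO2 (0.1 equiv), t‑BuOOH, salicylic acid (cat.), CH2Cl2, rt; filter; then MnO2, CH2Cl2, rt
Reagents that add atoms: tert-butyl hydroperoxide CC(C)(C)OO
Why: Catalytic SeO2 allylic oxidation (ene reaction, then [2,3]‑shift) is selective for the (E)‑methyl of the terminal, most electron‑rich trisubstituted alkene, and MnO2 converges the crude alcohol on the (E)‑enal.

Step 4
Reactants: 7 pent-4-ynoic acid; 8 (R)-4-benzyloxazolidin-2-one
Product: 10 (R)-4-benzyl-3-(pent-4-ynoyl)oxazolidin-2-one, via mixed pivalic anhydride 9 (not isolated)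
Conditions: t‑BuCOCl, Et3N, THF, −20 °C; then 8, LiCl, rt
Reagents that add atoms: none
Why: Mixed‑anhydride N‑acylation of the oxazolidinone is a standard auxiliary loading and leaves its stereocentre untouched.

Step 5
Reactants: 6 methyl (2E,6E,10E)-3-methoxy-4,7,11-trimethyl-12-oxododeca-2,6,10-trienoate; 10 (R)-4-benzyl-3-(pent-4-ynoyl)oxazolidin-2-one
Product: 12 methyl (2E,6E,10E,12R,13S)-13-[(R)-4-benzyl-2-oxooxazolidine-3-carbonyl]-12-hydroxy-3-methoxy-4,7,11-trimethylhexadeca-2,6,10-trien-15-ynoate, via trimethylsilyl ether 11 (not isolated)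
Conditions: MgCl2 (0.2 equiv), Et3N, Me3SiCl, EtOAc, rt; then CF3CO2H, MeOH, 0 °C
Reagents that add atoms: none
Why: In this magnesium‑catalysed, silylation‑driven anti‑aldol addition to a non‑enolisable enal, the chelated (Z)‑enolate should react through a boat transition state on the face opposite the benzyl group, so the (R)‑auxiliary sets 13S and the anti relationship sets 12R; acid methanolysis then removes the silyl group.

Step 6
Reactants: 12 the anti‑aldol adduct
Product: 13 methyl (2E,6E,10E,12R,13S)-13-[(R)-4-benzyl-2-oxooxazolidine-3-carbonyl]-3-methoxy-4,7,11-trimethyl-12-(triisopropylsilyloxy)hexadeca-2,6,10-trien-15-ynoate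
Conditions: i‑Pr3SiOTf, 2,6‑lutidine, CH2Cl2, 0 °C → rt
Reagents that add atoms: triisopropylsilyl triflate CC(C)[Si](OS(=O)(=O)C(F)(F)F)(C(C)C)C(C)C
Why: Silylation with the bulky triflate protects the allylic alcohol as a non‑participating ether that should survive the acidic cyclisation; no stereocentre is affected.

Step 7
Reactants: 13 the silylated imide
Product: 15 (2S,3R,4E,8E,12E)-12,14-dimethoxy-4,8,11-trimethyl-14-oxo-2-(prop-2-yn-1-yl)-3-(triisopropylsilyloxy)tetradeca-4,8,12-trienoic acid, via peroxy acid 14 (not isolated)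
Conditions: LiOH, H2O2, THF/H2O, 0 °C; then Na2SO3; then HCl to pH 3
Reagents that add atoms: hydrogen peroxide OO
Why: Hydroperoxide attacks the exocyclic imide carbonyl selectively (auxiliary cleavage without epimerisation), sulfite reduces the peroxy acid, and the deactivated vinylogous‑carbonate methyl ester should not be hydrolysed at 0 °C.

Step 8
Reactants: 15 the alkynoic acid
Product: 16 methyl (2E,6E,10E,12R)-3-methoxy-4,7,11-trimethyl-12-[(3S)-5-methylidene-2-oxooxolan-3-yl]-12-(triisopropylsilyloxy)dodeca-2,6,10-trienoate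
Conditions: AuCl (5 mol%), K2CO3 (10 mol%), MeCN, rt
Reagents that add atoms: none
Why: Gold‑catalysed 5‑exo‑dig cycloisomerisation of a γ‑alkynoic acid (anti‑oxyauration, protodeauration) gives the exocyclic enol lactone without touching the stereocentres.

Step 9
Reactants: 16 the enol lactone polyene
Product: 17 tricyclic lactone β‑keto ester (rings A–C: ring C is a methyl 3-methyl-2-oxocyclohexane-1-carboxylate trans‑fused to ring B; ring A is bridged by a γ‑lactone from its CH–C(=O) carbon to its C(CH3)–O carbon and carries OSi(iPr)3 on the CH next to the angular C–CH3; both angular methyls and the lactone bridge on one face, ring‑fusion hydrogens and silyloxy group on the other)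
Conditions: CF3SO3H (1.2 equiv), CH2Cl2, −78 °C; then H2O, −78 °C → rt
Reagents that add atoms: water O
Why: Proposed new method: protonation of the enol lactone at its terminal CH2 gives a tertiary acyloxycarbenium ion held in the five‑membered lactone, the (E)‑trisubstituted alkene attacks it through the only chair that keeps the lactone as a 1,3‑diaxial bridge (silyloxy group axial, anti to the future angular methyl), and antiperiplanar chair–chair propagation through the second (E)‑alkene to the α‑carbon of the methoxy enoate sets the trans‑anti‑trans fusions before hydrolysis of the terminal oxocarbenium ion unveils the ring C β‑keto ester; the closest known reaction types are acetal‑ and N‑acyliminium‑initiated cationic polyene cyclisations and Friedel–Crafts lactone formation from angelica‑type enol lactones.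

Step 10
Reactants: 18 methylmalonic acid
Product: 19 methylmalonyl dichloride (2-methylpropanedioyl dichloride)
Conditions: (COCl)2, DMF (cat.), CH2Cl2, 0 °C → rt
Reagents that add atoms: oxalyl chloride O=C(Cl)C(Cl)=O
Why: Standard conversion of a diacid into its diacid chloride under Vilsmeier catalysis.

Step 11
Reactants: 17 tricyclic lactone β‑keto ester; 19 methylmalonyl dichloride
Product: 21 bicyclo[3.3.1]nonane trione (ring C of 17 bridged between its two ketone α‑carbons by C(=O)–C(CH3)=C(OH); bridgeheads carry CH3 and CO2Me; drawn as one dione enol), via C‑acylated acid chloride 20 (not isolated)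
Conditions: LiN(iPr)2 (2.2 equiv), THF, −78 → −20 °C; 19 (1.1 equiv), −78 → 0 °C; then DMAP (0.2 equiv), rt
Reagents that add atoms: none
Why: Two equivalents of base convert 17 into the β‑keto ester dianion, whose more basic methyl‑bearing α′‑carbon is C‑acylated by one acid chloride of the symmetrical reagent from the axial face, giving the bond that becomes the ring D ketone–C(CH3) bond. The remaining enolate carbon (bearing CO2Me) then attacks the second acid chloride in a 6‑(enolexo)‑exo‑trig C‑acylation, giving the bond that becomes the C(OH)–C(CO2) bond and closing the six‑membered 1,3‑dione ring of a bicyclo[3.3.1]nonane; the closest known reaction types are the Effenberger α,α′‑annulation of cyclohexanone enol derivatives with malonyl dichloride and the γ,α‑difunctionalisation of β‑keto ester dianions. Both new quaternary stereocentres are fixed by the ring, because the three‑carbon bridge can only span the two α‑carbons diaxially on the face opposite the axial angular methyl, leaving CH3 and CO2Me equatorial. The selectivity needed is C‑ over O‑acylation in the second closure; lithium chelation of the β‑keto ester and DMAP‑mediated O→C acyl transfer should funnel any enol ester to the thermodynamically favoured, strongly acidic 2‑methyl‑1,3‑dione. The central carbon of 19 becomes the later lactone O–CH(CH3) carbon.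

Step 12
Reactants: 21 bicyclo[3.3.1]nonane trione
Product: 22 9‑methylidene dione (bridging ketone of 21 replaced by C=CH2)
Conditions: Zn, CH2Br2, TiCl4 (reagent pre‑formed at −40 °C), THF/CH2Cl2, 0 °C → rt
Reagents that add atoms: dibromomethane BrCBr
Why: In this Lombardo–Takai methylenation the non‑basic gem‑dimetallic reagent should add only to the bridging ketone, because the acidic 1,3‑dione is tied up as its titanium enolate, esters and lactones are inert, and the flat dione bridge leaves one face of the ketone open.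

Step 13
Reactants: 22 9‑methylidene dione
Product: 23 hydroxy dione (C(OH)(CH3) between the two ring ketones, hydroxyl exo)
Conditions: KN(SiMe3)2 (1.1 equiv), THF, −78 °C; 3-phenyl-2-(phenylsulfonyl)oxaziridine; AcOH, −78 °C
Reagents that add atoms: 3-phenyl-2-(phenylsulfonyl)oxaziridine O=S(=O)(N1OC1c1ccccc1)c1ccccc1
Why: Electrophilic hydroxylation of the potassium dione enolate by the N‑sulfonyloxaziridine occurs at the central carbon from the open exo face and spares the 1,1‑disubstituted alkene; the new centre is erased in step 14.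

Step 14
Reactants: 23 hydroxy dione
Product: 24 α‑ketol (bicyclo[3.2.1]octane: ring D cyclopentanone whose carbinol carbon carries OH endo and acetyl exo, syn to CO2Me)
Conditions: Sc(OTf)3 (0.2 equiv), CH2Cl2, rt
Reagents that add atoms: none
Why: In this Lewis‑acid α‑ketol rearrangement Sc(OTf)3 should chelate the ketone next to the ester‑bearing bridgehead together with the ester carbonyl, so the other acyl carbon migrates suprafacially onto it, contracting the ring to the cyclopentanone and placing the new tertiary hydroxyl endo and the acetyl group exo.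

Step 15
Reactants: 24 α‑ketol
Product: 27 brasilianoid F, via hydroxy ester 25 (not isolated), via silyl ether lactone 26 (not isolated)
Conditions: (S)-2-methyl-CBS-oxazaborolidine (0.3 equiv), catecholborane (2 equiv), toluene, −78 °C; MeOH; then HF·pyridine, THF, 0 °C → rt
Reagents that add atoms: none
Why: Corey–Bakshi–Shibata reduction of the methyl ketone under catalyst control should give the (R)‑carbinol (the flanked ring ketone and the alkene are not expected to react with catecholborane at −78 °C), which lactonises onto the syn methyl ester, and HF·pyridine then cleaves the silyl ether.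

**Compound list**

1 | geranyl bromide | CC(C)=CCC/C(C)=C/CBr | starting material
2 | methyl 3-oxopentanoate | CCC(=O)CC(=O)OC | starting material
3 | methyl (6E)-4,7,11-trimethyl-3-oxododeca-6,10-dienoate | COC(=O)CC(=O)C(C)C/C=C(C)/CCC=C(C)C | intermediate
4 | methyl (2E,6E)-3-methoxy-4,7,11-trimethyldodeca-2,6,10-trienoate | COC(=O)/C=C(/OC)C(C)C/C=C(C)/CCC=C(C)C | intermediate
5 | methyl (2E,6E,10E)-12-hydroxy-3-methoxy-4,7,11-trimethyldodeca-2,6,10-trienoate | COC(=O)/C=C(/OC)C(C)C/C=C(C)/CC/C=C(C)/CO | intermediate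
6 | methyl (2E,6E,10E)-3-methoxy-4,7,11-trimethyl-12-oxododeca-2,6,10-trienoate | COC(=O)/C=C(/OC)C(C)C/C=C(C)/CC/C=C(C)/C=O | intermediate
7 | pent-4-ynoic acid | C#CCCC(=O)O | starting material
8 | (R)-4-benzyloxazolidin-2-one | O=C1N[C@H](Cc2ccccc2)CO1 | starting material
9 | pent-4-ynoic pivalic anhydride | C#CCCC(=O)OC(=O)C(C)(C)C | intermediate
10 | (R)-4-benzyl-3-(pent-4-ynoyl)oxazolidin-2-one | C#CCCC(=O)N1[C@H](Cc2ccccc2)COC1=O | intermediate
11 | O‑trimethylsilyl anti‑aldol adduct (12R,13S) | C#CC[C@H](C(=O)N1[C@H](Cc2ccccc2)COC1=O)[C@@H](O[Si](C)(C)C)/C(C)=C/CC/C(C)=C/CC(C)/C(OC)=C\C(=O)OC | intermediate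
12 | anti‑aldol adduct, methyl (2E,6E,10E,12R,13S)-13-[(R)-4-benzyl-2-oxooxazolidine-3-carbonyl]-12-hydroxy-3-methoxy-4,7,11-trimethylhexadeca-2,6,10-trien-15-ynoate | C#CC[C@H](C(=O)N1[C@H](Cc2ccccc2)COC1=O)[C@@H](O)/C(C)=C/CC/C(C)=C/CC(C)/C(OC)=C\C(=O)OC | intermediate
13 | 12‑O‑triisopropylsilyl ether of 12 | C#CC[C@H](C(=O)N1[C@H](Cc2ccccc2)COC1=O)[C@@H](O[Si](C(C)C)(C(C)C)C(C)C)/C(C)=C/CC/C(C)=C/CC(C)/C(OC)=C\C(=O)OC | intermediate
14 | (2S,3R,4E,8E,12E)-12,14-dimethoxy-4,8,11-trimethyl-14-oxo-2-(prop-2-yn-1-yl)-3-(triisopropylsilyloxy)tetradeca-4,8,12-trieneperoxoic acid | C#CC[C@H](C(=O)OO)[C@@H](O[Si](C(C)C)(C(C)C)C(C)C)/C(C)=C/CC/C(C)=C/CC(C)/C(OC)=C\C(=O)OC | intermediate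
15 | (2S,3R,4E,8E,12E)-12,14-dimethoxy-4,8,11-trimethyl-14-oxo-2-(prop-2-yn-1-yl)-3-(triisopropylsilyloxy)tetradeca-4,8,12-trienoic acid | C#CC[C@H](C(=O)O)[C@@H](O[Si](C(C)C)(C(C)C)C(C)C)/C(C)=C/CC/C(C)=C/CC(C)/C(OC)=C\C(=O)OC | intermediate
16 | methyl (2E,6E,10E,12R)-3-methoxy-4,7,11-trimethyl-12-[(3S)-5-methylidene-2-oxooxolan-3-yl]-12-(triisopropylsilyloxy)dodeca-2,6,10-trienoate | C=C1C[C@H](C(=O)O1)[C@@H](O[Si](C(C)C)(C(C)C)C(C)C)/C(C)=C/CC/C(C)=C/CC(C)/C(OC)=C\C(=O)OC | intermediate
17 | tricyclic lactone β‑keto ester (rings A–C, as described in step 9) | O=C1[C@@H](C)C[C@H]2[C@]3(C)[C@H](O[Si](C(C)C)(C(C)C)C(C)C)[C@@H]4C[C@@](C)(OC4=O)[C@H]3CC[C@]2(C)[C@H]1C(=O)OC | intermediate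
18 | methylmalonic acid | CC(C(=O)O)C(=O)O | starting material
19 | methylmalonyl dichloride | CC(C(=O)Cl)C(=O)Cl | intermediate
20 | C‑acylated acid chloride (17 bearing C(=O)CH(CH3)C(=O)Cl on the methyl‑bearing α‑carbon) | O=C1[C@](C)(C(=O)C(C)C(=O)Cl)C[C@H]2[C@]3(C)[C@H](O[Si](C(C)C)(C(C)C)C(C)C)[C@@H]4C[C@@](C)(OC4=O)[C@H]3CC[C@]2(C)[C@H]1C(=O)OC | intermediate
21 | bicyclo[3.3.1]nonane trione (enol form) | O=C1[C@@]2(C)C[C@H]3[C@]4(C)[C@H](O[Si](C(C)C)(C(C)C)C(C)C)[C@@H]5C[C@@](C)(OC5=O)[C@H]4CC[C@]3(C)[C@]1(C(=O)OC)C(O)=C(C)C2=O | intermediate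
22 | 9‑methylidene dione (enol form) | C=C1[C@@]2(C)C[C@H]3[C@]4(C)[C@H](O[Si](C(C)C)(C(C)C)C(C)C)[C@@H]5C[C@@](C)(OC5=O)[C@H]4CC[C@]3(C)[C@]1(C(=O)OC)C(O)=C(C)C2=O | intermediate
23 | 3‑hydroxy‑3‑methyl‑2,4‑dione (hydroxyl exo) | C=C1[C@@]2(C)C[C@H]3[C@]4(C)[C@H](O[Si](C(C)C)(C(C)C)C(C)C)[C@@H]5C[C@@](C)(OC5=O)[C@H]4CC[C@]3(C)[C@]1(C(=O)OC)C(=O)[C@@](C)(O)C2=O | intermediate
24 | α‑ketol with acetyl group (bicyclo[3.2.1]octane) | C=C1[C@@]2(C)C[C@H]3[C@]4(C)[C@H](O[Si](C(C)C)(C(C)C)C(C)C)[C@@H]5C[C@@](C)(OC5=O)[C@H]4CC[C@]3(C)[C@]1(C(=O)OC)[C@@](O)(C(C)=O)C2=O | intermediate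
25 | hydroxy ester ((R)-1-hydroxyethyl in place of acetyl) | C=C1[C@@]2(C)C[C@H]3[C@]4(C)[C@H](O[Si](C(C)C)(C(C)C)C(C)C)[C@@H]5C[C@@](C)(OC5=O)[C@H]4CC[C@]3(C)[C@]1(C(=O)OC)[C@@](O)([C@@H](C)O)C2=O | intermediate
26 | O‑triisopropylsilyl brasilianoid F | C=C1[C@@]2(C)C[C@H]3[C@]4(C)[C@H](O[Si](C(C)C)(C(C)C)C(C)C)[C@@H]5C[C@@](C)(OC5=O)[C@H]4CC[C@]3(C)[C@@]13C(=O)O[C@H](C)[C@@]3(O)C2=O | intermediate
27 | brasilianoid F | C=C1[C@@]2(C)C[C@H]3[C@]4(C)[C@H](O)[C@@H]5C[C@@](C)(OC5=O)[C@H]4CC[C@]3(C)[C@@]13C(=O)O[C@H](C)[C@@]3(O)C2=O | target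

**Step count and risks**

Total steps: 15. Longest linear sequence: 13 (steps 1–3, 5–9, 11–15); steps 4 and 10 are side branches.

Steps most likely to fail:

Step 9 (proposed new method). The acid may protonate a trisubstituted alkene instead of the enol lactone; the β‑silyloxy cation formed after the first ring closure may undergo a 1,2‑hydride shift; or the first ring may close through a boat, giving the wrong ring fusion. The fallback runs from 13 to 17 with known chemistry. Reductive removal of the auxiliary with LiBH4 gives the primary alcohol F1. AuCl‑catalysed 5‑exo‑dig hydroalkoxylation gives the exocyclic enol ether F2. Enol ethers are protonated far more readily than trisubstituted alkenes, so camphorsulfonic acid in CH2Cl2 generates a cyclic alkoxycarbenium ion. This is a classical Prins/acetal‑type initiator held in the same five‑membered tether, so the same chair cascade should give the tricyclic ether F3 after aqueous work‑up. RuCl3/NaIO4 then oxidises the ether CH2 to the lactone carbonyl and returns to 17.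

Step 11 (key step). After the first C‑acylation the ring may close through the enolate oxygen, or the diacid chloride may link two molecules. The fallback runs from 17 to 21. Compound 17 is converted with LiN(iPr)2/Me3SiCl (two rounds) into the bis(trimethylsilyl) dienol ether F4, whose two nucleophilic carbons are the same two α‑carbons. Me3SiOTf‑catalysed Effenberger‑type annulation with 19 in CH2Cl2 at −78 °C still forms both bonds in one operation, now under electrophilic activation, and gives 21 after work‑up.

Step 12. The bridging ketone between two quaternary carbons may resist the bulky titanium–zinc reagent, or an ester carbonyl may be attacked instead. The fallback runs from 21 to 22 as a two‑stage Peterson olefination. The small nucleophile Me3SiCH2MgCl/CeCl3 adds to the bridging ketone (the dione being protected as its enolate) to give the β‑hydroxysilane F5, and BF3·OEt2‑mediated elimination gives 22.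

**Further compounds**

F1 | step 9 | methyl (2E,6E,10E,12R,13R)-13-(hydroxymethyl)-3-methoxy-4,7,11-trimethyl-12-(triisopropylsilyloxy)hexadeca-2,6,10-trien-15-ynoate | C#CC[C@H](CO)[C@@H](O[Si](C(C)C)(C(C)C)C(C)C)/C(C)=C/CC/C(C)=C/CC(C)/C(OC)=C\C(=O)OC
F2 | step 9 | methyl (2E,6E,10E,12R)-3-methoxy-4,7,11-trimethyl-12-[(3R)-5-methylideneoxolan-3-yl]-12-(triisopropylsilyloxy)dodeca-2,6,10-trienoate | C=C1C[C@H](CO1)[C@@H](O[Si](C(C)C)(C(C)C)C(C)C)/C(C)=C/CC/C(C)=C/CC(C)/C(OC)=C\C(=O)OC
F3 | step 9 | tricyclic ether β‑keto ester (17 with the lactone C=O replaced by CH2) | O=C1[C@@H](C)C[C@H]2[C@]3(C)[C@H](O[Si](C(C)C)(C(C)C)C(C)C)[C@@H]4C[C@@](C)(OC4)[C@H]3CC[C@]2(C)[C@H]1C(=O)OC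
F4 | step 11 | bis(trimethylsilyl) dienol ether of 17 (ketene acetal geometry not defined) | COC(O[Si](C)(C)C)=C1C(O[Si](C)(C)C)=C(C)C[C@H]2[C@]3(C)[C@H](O[Si](C(C)C)(C(C)C)C(C)C)[C@@H]4C[C@@](C)(OC4=O)[C@H]3CC[C@@]21C
F5 | step 12 | β‑hydroxysilane (21 with C(OH)CH2SiMe3 at the bridging carbon; carbinol configuration not defined) | C[Si](C)(C)CC1(O)[C@@]2(C)C[C@H]3[C@]4(C)[C@H](O[Si](C(C)C)(C(C)C)C(C)C)[C@@H]5C[C@@](C)(OC5=O)[C@H]4CC[C@]3(C)[C@]1(C(=O)OC)C(O)=C(C)C2=O
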